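All runs are simulated for an exercise; noise was put on by code.

One first-order constant cannot describe the electrophile in the grey run. Over the first 2.00 min it falls with k_b = 0.471 /min, but from there to 15.0 min with the slower tail constant k_t = 0.122 /min, the logarithmic slope of the grey readings after the burst, a reading that carries their scatter.

| flask | electrophile | nucleophile | scavenger | remark | time |
|---|---|---|---|---|---|
| teal | 10 mM | 12 mM | 8 mM | run made earlier |  |
| grey | 10 mM | 12 mM | 17 mM | run made earlier |  |
| dusk | 10 mM | 12.0 mM | 15.0 mM |  | 30 min |
| dawn | 10 mM | 12.0 mM | 20.0 mM |  | 30 min |

- teal (time / min: electrophile / %, target / %): 2.00: 40, 52; 4.00: 33, 54; 6.00: 26, 52; 8.00: 22, 51; 10.0: 20, 52; 12.0: 14, 54; 15.0: 16, 48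
- grey (time / min: electrophile / %, target / %): 2.00: 39, 52; 4.00: 33, 51; 6.00: 25, 57; 8.00: 23, 57; 10.0: 15, 55; 12.0: 12, 58; 15.0: 8, 59

(readings scatter by 2 percentage points)



- part of the electrophile that has reacted at the end, dusk
- part of the electrophile that has reacted at the end, dawn
- what raising the concentration of scavenger from its lowest to its highest value here does to the part of the electrophile that has reacted (changes below 5 percentage points count as none) (it rises / it falls / no change)

1. The bench rule is to extrapolate the tail. From grey's 8% at 15.0 min, k_t leaves 1.29% at 30 min, so this reckoning gives 98.7% reacted for dusk and for dawn alike.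

2. The rule has a border, found with ρ, the charge of scavenger over that of electrophile. Grey has ρ = 1.70, between dusk at 1.50 and dawn at 2.00. Teal has ρ = 0.800, and its tail constant reads 0.0705 /min, slower than k_t, so grey's constant does not carry down to teal.

3. Teal's constant on the same start leaves 2.78%, a spread of 1.5 percentage points, less than 5 points. This reckoning therefore expects no change from dusk to dawn.

4. The forecast gives 97% for dusk, 97% for dawn and no change, allowing “a little more if the tail slows as nucleophile depletes”. Its percentages stand below the reckoning above, and the trend is the same.

5. The flasks give 98.6% for dusk and 99.1% for dawn, so the trend is no change, with a change of 0.45 points.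

    electrophile + target → side product (k = 9.13 /M/min)
    nucleophile + acid set free ⇌ protonated nucleophile, settled at all times (K = 20000 /M)
    acid set free + scavenger → scavenged by-product (k = 37.3 /M/min)
    electrophile + nucleophile → acid set free + target (k = 104 /M/min)
    nucleophile + acid set free ⇌ idle adduct, settled at all times (K = 150 /M)

Carried from dusk's 9.77% at 15.0 min, k_t gives 1.57% at 30.0 min, and dusk holds 1.36% electrophile then. In dawn the selectivity drifts: electrophile goes to target 12 times as fast as to side product at 0.690 min, but 2.3 times as fast at 30.0 min. At 30.0 min dawn holds 58.9% target and 40.2% side product, each side product counted as two electrophile.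

6. A second flask is dawn stopped at 8.0 min. From grey's 39% at 2.00 min, k_t leaves 18.8%, so 81.2% reacted. The computed flask has 80.1% reacted.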